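Start with an easy subtraction on the flask. By the listed steps, each product molecule costs one partner and each protic impurity costs one too, so 0.450 M of partner less 6.00 mM of impurity is what can reach the two products. Against both substrates together that is 74.0%, the partner budget: the ceiling on both products together, with partner as limiting reagent. The impurity is the small correction, 1.00% on the same scale.

| flask | left-handed substrate | right-handed substrate | partner | protic impurity | catalyst | remark | time |
|---|---|---|---|---|---|---|---|
| midnight | 0.30 M | 0.30 M | 0.45 M | 6 mM | 1.5 mM | the very flask that is asked about, followed so far |  |
| autumn | 0.30 M | 0.30 M | 0.45 M | 9 mM | 1.5 mM | run made earlier |  |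
| flask | 0.30 M | 0.30 M | 0.450 M | 6.00 mM | 1.5 mM |  | 2.5 d |

- midnight (time / h: left-handed product / %): 15.0: 23.8; 20.0: 27.2; 25.0: 29.7; 30.0: 31.7
- autumn (time / h: left-handed product / %): 15.0: 22.9; 20.0: 26.1; 25.0: 28.4

(standard deviation of a reading: 0.5 percentage points)

* the best time, 2.5 d at the latest, for left-handed product
* the amount of left-handed product, in percent of the left-handed substrate and right-handed substrate together charged, at that time
* the first time at which left-handed product reaches 11%, in the same percent

Now a ladder of times, fastest first, from the midnight run, which is this flask followed so far. At the pace of left-handed product up to the first reading, the impurity's correction is worth 0.630 h and the whole budget 46.6 h. At the pace between the last two readings, a rough figure given the scatter and a quarter of the early one, the budget is worth 185 h. Right-handed product is not read in the midnight run, so these rungs give no date at which partner runs out.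

The forecast says 2.5 d, 38% and 0.19 d, on the ground that “Left-handed product has no listed loss route, so it can only rise”. The budget gives no figure for left-handed product by itself; those numbers are the forecast's.

The flask gives 2.50 d, 37.6% and 0.186 d.

    partner + catalyst + left-handed substrate → catalyst + left-handed product (k = 6.90 M⁻² min⁻¹)
    partner + catalyst + right-handed substrate → catalyst + right-handed product (k = 3.10 M⁻² min⁻¹)
    catalyst ⇌ dormant form (K = 3.90, k = 0.0940 min⁻¹)
    partner + protic impurity → quenched reagent (k = 0.980 M⁻¹ min⁻¹)

Half of the quench's turnover is done after 0.0264 h, half of the right-handed path's after 0.575 d, so the correction is paid before the products have gone far. At 2.50 d the two products stand at 60.8% against the budget of 74.0%, and partner at 17.6% of its charge. In the neighbour read at 6.0 d, partner at 4.9% of its charge leaves the budget 70.4% for the products; computed, they hold 42.1% and 28.2%, together 70.3%.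

The runs come from a simulation for substances that don't exist; the scatter is artificial.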